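## Analysis of the target

The target is an 18-membered macrocyclic bis(bibenzyl) of the marchantin type. Four benzene rings are joined in a cycle by two diaryl ether links (A-6–O–B-1 and C-3–O–D-1) and two ethano bridges (B-3–CH2CH2–C-1 and D-4–CH2CH2–A-5). Ring positions are written here with a hyphen, and hyphen-free labels such as A5 are kept for compounds of the rejected strategies. Ring A is a 1,2,3,4-tetrasubstituted hydroquinone monomethyl ether (A-1 OMe, A-4 OH, A-5 CH2, A-6 O-aryl), ring B is meta-linked, ring C has a free phenol at C-4 next to its ether oxygen at C-3, and ring D is para-linked. There is no stereocentre, so nothing has to be set or related. The sensitive functions are the two free phenols and the electron-rich ring A, which oxidises easily to a quinone, and the A-1 methyl ether must stay distinct from both hydroxyls to the end. Two things make the synthesis hard: closing a fairly rigid 18-membered ring, and the contiguous substitution of ring A, where the bridge carbon A-5 sits between the A-4 hydroxyl and the A-6 aryloxy group at a site that ordinary electrophilic substitution of a phenol would not select. The plan rests on this triad: an oxygen at A-4 and a carbon at A-5 on adjacent atoms, next to an inductively withdrawing aryloxy group at A-6, is the pattern left when a formamide C=O adds across a 3-aryloxybenzyne spanning A-4 and A-5.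

## Retrosynthetic reasoning

**Phenol protection.** The two O–benzyl bonds of 26 are cut last. Benzyl ethers on A-4 and C-4 fall together under hydrogenolysis, which leaves the A-1 methyl ether, both diaryl ethers and the ethano bridges alone, so 27 comes from 26 in one clean step.

**Ring opening at D-4–CH2.** The macrocycle 26 is opened at the sp2–sp3 bond between ring D and the D–A bridge, giving the alkylborane 25 and, before hydroboration, the styrene 24 with a ring D bromide. This bond is chosen because D-4 is an unhindered para position, whereas A-5 is flanked by two oxygens. Cutting either diaryl ether would require a macrocyclic etherification, the A-6 one at a doubly ortho-substituted carbon. The forward reaction is an intramolecular B-alkyl Suzuki–Miyaura coupling that must beat oligomerisation.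

**Two-carbon stub on ring A.** The vinyl group of 24 is traced to the aldehyde 23 by a one-carbon olefination, and the A-4 benzyl ether of 23 to the free phenol 22. Ring A is thereby reduced to a salicylaldehyde: hydroxyl at A-4, formyl at A-5.

**Aryne–formamide insertion (key).** In 22 the A-4–O bond and the A-5–CHO bond are cut together, leading to the aryne 20 and N,N-dimethylformamide 19, and 20 to the ortho-silylaryl triflate 18. An ortho-hydroxy aldehyde is the direct retron of this insertion, and the A-6 aryloxy group fixes its orientation. Formylating an A-4 phenol instead would go to the open A-3 position, and a lithiation–formylation at this stage would not tolerate the ring D bromide. The gain is that both substituents of the most crowded edge of ring A arrive in one operation on the fully assembled open chain.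

**Aryne precursor.** The triflate 18 is traced through the phenol 17 to the diethylcarbamate 16 (S–O and carbamoyl C–O bonds). The carbamate is kept as long as possible because it is the group that directed silicon to A-5 and it withstands all intervening chemistry; the fluoride-labile triflate is made only just before it is used.

**B–C bridge.** The central bond of the B-3–CH2CH2–C-1 bridge in 16 is cut as the C=C bond of the stilbene 15, which comes from the ylide 14 (from phosphonium salt 10) and the aldehyde 13. A Wittig union is chosen over a cross-coupling because the ring D bromide of 13 must survive. The resulting alkene needs a reduction that spares C–Br, O–benzyl and C–Si.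

**C–O–D ether.** 13 is cut at the C-3–O–D-1 ether into the phenol 11 and the boronic acid 12. An oxidative copper coupling at room temperature brings in ring D with its bromide intact.

**Phosphonium salt.** 10 is traced to the benzylic bromide 9 and then to the tolyl compound 8. A methyl group is used as the ring B handle because it is the one benzylic function that is inert to the alkyllithium needed earlier.

**C–Si bond at A-5.** 8 is cut at the A-5–Si bond to the aryllithium 7 and the carbamate 6. A-5–H lies between the carbamate oxygen and the aryloxy oxygen, the most acidic ring position, so directed ortho-metalation places silicon exactly where the aryne must later form. This step has to precede any aryl bromide.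

**Ring A and the A–O–B ether.** 6 comes from the phenol 5, 5 from the aldehyde 3 via the formate 4 (aryl C–CHO to C–O), and 3 from isovanillin 1 and 3-iodotoluene 2 (A-6–O–B-1 bond). Isovanillin already holds the A-1 methoxy and A-6 hydroxyl in the right relation, its formyl group marks A-4, and the hindered diaryl ether is made while A-5 is still unsubstituted.

## Alternatives that were turned down

**Alternative 1:** Sulfone ring contraction.
- Disconnection: the CH2–CH2 bond of the D–A bridge is replaced by a CH2–SO2–CH2 unit, giving the 19-membered dibenzylic sulfone A2.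
- Forward key step: irradiation or flash vacuum pyrolysis of A2 would expel the sulfonyl group as gas; the two tethered benzylic radicals recombine to the 18-membered diisopropyl ether A1, which is then dealkylated.
- For: the large ring is first closed by a forgiving C–S bond, and the C–C bond then forms between radicals already held together, with no metal and no aryl halide.
- Against: A2 still needs a ring A with a benzylic carbon at A-5 between two oxygens, so the ring A problem is untouched. The A-5 benzylic radical is twisted by its two ortho substituents, which favours hydrogen abstraction and disproportionation over recombination. Diaryl ethers absorb in the same UV range. Pyrolysis asks a heavy, involatile polyether to reach the gas phase. Thioether closure, oxidation and extrusion are three operations for one bond, before a selective ether cleavage.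
- Comparison: on the entropy of ring closure this alternative is as strong or stronger than a palladium macrocyclisation. The chosen route offers instead a mild catalytic closure that tolerates every group present, and an actual answer to the ring A pattern.

**Alternative 2:** Cyclobutenone ring expansion.
- Disconnection: ring A itself is cut at A-3–A-4 and traced to the 4-methoxy-4-vinylcyclobutenone A4.
- Forward key step: heating A4 opens the four-membered ring (4π, the alkoxy group turning outward) to a dienylketene, which closes by 6π electrocyclisation and tautomerises to the phenol A3.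
- For: the positions of all four ring A substituents are written into A4, so regiochemistry does not depend on any directing effect. The A-4 hydroxyl appears free beside an A-1 methyl ether with no protecting-group exchange. The step is thermal and neutral.
- Against: A4 needs about half a dozen squarate manipulations (aryloxy exchange, chain introduction, vinyl addition, O-methylation), with an aryl vinylogous ester that organometallics can displace. A3 contains only rings A, B and D, so ring C, the B–C bridge and a macrocyclic C–O–D etherification still lie ahead; the last is harder than a C–C closure.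
- Comparison: this alternative is stronger on regiochemical certainty and on keeping the A-4 oxygen once it is made. The chosen route has to install that oxygen twice, since the Dakin oxygen leaves as triflate. In return it takes ring A ready-made from isovanillin, joins the fragments by robust reactions and reaches the target in fewer steps.

**Alternative 3:** Quinone monoketal addition–elimination.
- Disconnection: the A-6–O bond of the A–O–B ether is cut as the ring-closing bond, leading to the open-chain bromo quinone monoketal A6 with a silyl-protected ring B phenol (a tert-butyldimethylsilyl ether is assumed).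
- Forward key step: fluoride would free the ring B phenoxide of A6, which adds to the bromine-bearing β-carbon A-6 of the dienone and expels bromide, closing the 18-membered ring to the macrocyclic monoketal A5. Reductive aromatisation and debenzylation would follow.
- For: the most hindered ether is formed by an electronically strongly driven vinylogous substitution without metal. A5 is one reduction away from a ring A whose A-1 methoxy and A-4 hydroxyl are already differentiated.
- Against: the electrophilic carbon is tetrasubstituted, wedged between the quaternary ketal carbon and the α-alkyl chain, and must be reached within an 18-membered transition state. 1,2-Addition, intermolecular attack and loss of the ketal compete. A6 itself requires a 2-alkyl-3-bromo-4-methoxyphenol (again a contiguously tetrasubstituted arene) and an oxidative dearomatisation in the presence of other electron-rich rings.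
- Comparison: the end game of this alternative is shorter and metal-free. The chosen route separates the two hard problems: the crowded A–O–B ether is made first on unhindered isovanillin, and the ring is closed later at the unhindered ring D carbon.

Key step: step 12

Assumption: the target has no stereogenic element that needs control (the cyclophane conformers are taken to interconvert), and the stilbene 15 is carried forward as an E/Z mixture because the double bond is saturated in the next step.

Shorthand in names: "BCD-phenoxy" = 3-{2-[4-(benzyloxy)-3-(4-bromophenoxy)phenyl]ethyl}phenoxy, i.e. rings B, C and D with the B–C ethano bridge, the C-4 benzyl ether and the ring D bromide.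

## Route

Step 1
Reactants: 1 isovanillin (3-hydroxy-4-methoxybenzaldehyde); 2 3-iodotoluene
Product: 3 4-methoxy-3-(3-methylphenoxy)benzaldehyde
Conditions: CuI (10 mol %), N,N-dimethylglycine hydrochloride (30 mol %), Cs2CO3, 1,4-dioxane, 90 °C
Reagents that add atoms: none
Why: Amino-acid-ligated Ullmann diaryl ether coupling of a guaiacol-type phenoxide with an aryl iodide; the aldehyde and the tolyl methyl are inert, and the A-6–O–B-1 ether is made while A-5 is still unsubstituted.

Step 2
Reactants: 3 4-methoxy-3-(3-methylphenoxy)benzaldehyde
Product: 5 4-methoxy-3-(3-methylphenoxy)phenol, via aryl formate 4 (not isolated)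
Conditions: mCPBA, CH2Cl2, rt; aq. NaHCO3 wash; then K2CO3 (cat.), MeOH, rt
Reagents that add atoms: 3-chloroperbenzoic acid, O=C(OO)c1cccc(Cl)c1
Why: Dakin-type oxidation by Baeyer–Villiger rearrangement: the electron-rich para-methoxyaryl group migrates in the Criegee adduct to give formate 4, which catalytic carbonate in methanol transesterifies to phenol 5.

Step 3
Reactants: 5 4-methoxy-3-(3-methylphenoxy)phenol
Product: 6 4-methoxy-3-(3-methylphenoxy)phenyl N,N-diethylcarbamate
Conditions: Et2NCOCl, K2CO3, MeCN, reflux
Reagents that add atoms: N,N-diethylcarbamoyl chloride, CCN(CC)C(Cl)=O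
Why: O-Carbamoylation of the phenoxide; the tertiary carbamate is the strongest oxygen-based director for the next step and withstands radical bromination, ylides and diimide.

Step 4
Reactants: 6 4-methoxy-3-(3-methylphenoxy)phenyl N,N-diethylcarbamate
Product: 8 4-methoxy-3-(3-methylphenoxy)-2-(trimethylsilyl)phenyl N,N-diethylcarbamate, via aryllithium 7 (not isolated)
Conditions: s-BuLi, TMEDA, THF, −78 °C; then TMSCl, −78 °C → rt
Reagents that add atoms: sec-butyllithium, [Li]C(C)CC (supplies the lithium of 7 only); chlorotrimethylsilane, C[Si](C)(C)Cl
Why: Directed ortho-metalation: the A-5 hydrogen lies between the carbamate and the aryloxy oxygen and should be removed faster than any other ring hydrogen or the benzylic methyl. At −78 °C aryllithium 7 does not undergo anionic Fries migration and is trapped by the chlorosilane.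

Step 5
Reactants: 8 4-methoxy-3-(3-methylphenoxy)-2-(trimethylsilyl)phenyl N,N-diethylcarbamate
Product: 9 3-[3-(bromomethyl)phenoxy]-4-methoxy-2-(trimethylsilyl)phenyl N,N-diethylcarbamate
Conditions: NBS (1.05 equiv), AIBN (cat.), PhCF3, 80 °C
Reagents that add atoms: N-bromosuccinimide, O=C1CCC(=O)N1Br
Why: Wohl–Ziegler radical bromination at the only benzylic C–H position; in a non-polar solvent the radical chain should outrun ionic bromination of ring A, whose nucleophilicity is lowered by the carbamate.

Step 6
Reactants: 9 3-[3-(bromomethyl)phenoxy]-4-methoxy-2-(trimethylsilyl)phenyl N,N-diethylcarbamate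
Product: 10 {3-[3-(diethylcarbamoyloxy)-6-methoxy-2-(trimethylsilyl)phenoxy]benzyl}triphenylphosphonium bromide
Conditions: PPh3, toluene, reflux
Reagents that add atoms: triphenylphosphine, c1ccc(cc1)P(c1ccccc1)c1ccccc1
Why: SN2 quaternisation of triphenylphosphine by a primary benzylic bromide; the salt should precipitate from toluene.

Step 7
Reactants: 11 4-(benzyloxy)-3-hydroxybenzaldehyde; 12 4-bromophenylboronic acid
Product: 13 4-(benzyloxy)-3-(4-bromophenoxy)benzaldehyde
Conditions: Cu(OAc)2 (20 mol %), pyridine, 4 Å MS, CH2Cl2, O2 (1 atm), rt
Reagents that add atoms: none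
Why: Chan–Lam oxidative O-arylation under divalent copper catalysis at room temperature; the C–B bond reacts while the aryl bromide and the aldehyde stay untouched, which a Ullmann coupling with a dihaloarene could not guarantee.

Step 8
Reactants: 10 {3-[3-(diethylcarbamoyloxy)-6-methoxy-2-(trimethylsilyl)phenoxy]benzyl}triphenylphosphonium bromide; 13 4-(benzyloxy)-3-(4-bromophenoxy)benzaldehyde
Product: 15 3-(3-{2-[4-(benzyloxy)-3-(4-bromophenoxy)phenyl]ethenyl}phenoxy)-4-methoxy-2-(trimethylsilyl)phenyl N,N-diethylcarbamate (E/Z mixture), via phosphorus ylide 14 (not isolated)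
Conditions: K2CO3, 18-crown-6 (cat.), CH2Cl2, reflux
Reagents that add atoms: none
Why: Wittig olefination of a semi-stabilised benzylic ylide under solid–liquid phase-transfer conditions, mild enough for the carbamate, the aryl silane and the aryl bromide; the alkene geometry is irrelevant.

Step 9
Reactants: 15 stilbene (E/Z mixture)
Product: 16 3-(BCD-phenoxy)-4-methoxy-2-(trimethylsilyl)phenyl N,N-diethylcarbamate
Conditions: TsNHNH2 (excess), NaOAc, THF/H2O, reflux
Reagents that add atoms: none
Why: Diimide reduction: diimide released from the sulfonyl hydrazide transfers two hydrogens to the C=C bond in a concerted syn fashion and does not touch C–Br, O–benzyl, C–Si or the carbamate, unlike hydrogenation over palladium.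

Step 10
Reactants: 16 3-(BCD-phenoxy)-4-methoxy-2-(trimethylsilyl)phenyl N,N-diethylcarbamate
Product: 17 3-(BCD-phenoxy)-4-methoxy-2-(trimethylsilyl)phenol
Conditions: Cp2Zr(H)Cl (3 equiv), THF, rt; then aq. NH4Cl
Reagents that add atoms: none
Why: Reductive cleavage of a tertiary aryl O-carbamate by hydrozirconation of its carbonyl and collapse to the zirconium phenoxide and a formamide; the conditions are neutral and should spare the aryl bromide, the benzyl ether and the C–Si bond, where basic hydrolysis of a diethylcarbamate would need forcing.

Step 11
Reactants: 17 3-(BCD-phenoxy)-4-methoxy-2-(trimethylsilyl)phenol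
Product: 18 3-(BCD-phenoxy)-4-methoxy-2-(trimethylsilyl)phenyl trifluoromethanesulfonate
Conditions: Tf2O, pyridine, CH2Cl2, 0 °C
Reagents that add atoms: trifluoromethanesulfonic anhydride, O=S(=O)(OS(=O)(=O)C(F)(F)F)C(F)(F)F
Why: O-Sulfonylation of the phenol completes the ortho-silylaryl triflate; it is made directly before use so that the fluoride-labile aryne precursor is not carried through other steps.

Step 12
Reactants: 18 3-(BCD-phenoxy)-4-methoxy-2-(trimethylsilyl)phenyl trifluoromethanesulfonate; 19 N,N-dimethylformamide
Product: 22 2-(BCD-phenoxy)-6-hydroxy-3-methoxybenzaldehyde, via aryne 20 (not isolated), via ortho-quinone methide 21 (not isolated)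
Conditions: CsF (3 equiv), dry DMF (19, as solvent, about 5 mM in 18), rt → 40 °C; then H2O
Reagents that add atoms: N,N-dimethylformamide (compound 19), CN(C)C=O; water, O
Why: Fluoride attacks silicon in 18 and triflate leaves from A-4, giving the 3-aryloxy-4-methoxybenzyne 20. The closest known reaction type is the insertion of arynes into the C=O bond of formamides, which gives salicylaldehydes after hydrolysis and is regioselective for 3-alkoxybenzynes. The inductively withdrawing A-6 aryloxy group distorts the aryne so that the distal carbon A-4 is the electrophilic one; the DMF oxygen adds there and the carbanion develops at A-5, next to the oxygen that stabilises it, with the A-1 methoxy group and the steric shielding of A-5 acting in the same sense. The A-5 anion then closes onto the iminium carbon (stepwise formal [2+2], 4-exo-trig) to a transient benzoxete, which opens in a 4π electrocyclic process to the ortho-quinone methide 21; water adds to its aminomethylene carbon and dimethylamine is lost, releasing the aldehyde. No ring of the product is closed and no stereocentre is formed. The step needs regioselectivity, secured by the A-6 aryloxy group, and chemoselectivity: DMF as solvent should outcompete the tethered arenes for the aryne, the aryl bromide and the benzyl ether are inert to CsF, and keeping the mixture dry and dilute until 18 is consumed keeps the phenoxide of 22 and the intermediate 21 from adding to a second aryne.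

Step 13
Reactants: 22 2-(BCD-phenoxy)-6-hydroxy-3-methoxybenzaldehyde
Product: 23 6-(benzyloxy)-2-(BCD-phenoxy)-3-methoxybenzaldehyde
Conditions: BnBr, K2CO3, DMF, rt
Reagents that add atoms: benzyl bromide, BrCc1ccccc1
Why: Williamson etherification of the salicylaldehyde phenoxide; the benzyl group masks the acidic A-4 hydroxyl toward ylide and borane and leaves together with the C-4 benzyl group at the end.

Step 14
Reactants: 23 6-(benzyloxy)-2-(BCD-phenoxy)-3-methoxybenzaldehyde
Product: 24 1-(benzyloxy)-3-(BCD-phenoxy)-2-ethenyl-4-methoxybenzene
Conditions: Ph3PCH3Br, KOtBu, THF, 0 °C → rt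
Reagents that add atoms: methyltriphenylphosphonium bromide, C[P+](c1ccccc1)(c1ccccc1)c1ccccc1.[Br-]
Why: Wittig methylenation; the unstabilised ylide is small and reactive enough for the di-ortho-substituted, non-enolisable aldehyde.

Step 15
Reactants: 24 1-(benzyloxy)-3-(BCD-phenoxy)-2-ethenyl-4-methoxybenzene
Product: 26 dibenzyl ether of the target macrocycle, via alkylborane 25 (not isolated)
Conditions: 9-BBN, THF, rt → 50 °C; then syringe-pump addition to Pd(dppf)Cl2 (10 mol %), AsPh3 (20 mol %), Cs2CO3, DMF/THF/H2O, 60 °C, final concentration about 2 mM
Reagents that add atoms: 9-borabicyclo[3.3.1]nonane, B1C2CCCC1CCC2 (supplies the boron of 25 only)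
Why: Anti-Markovnikov hydroboration puts boron on the terminal carbon of the twisted styrene, and the intramolecular B-alkyl Suzuki–Miyaura coupling then closes the 18-membered ring at the D-4–CH2 bond. Zerovalent palladium inserts into the unhindered ring D C–Br bond, base-assisted transmetalation delivers the primary alkyl group, and slow addition at high dilution favours cyclisation over oligomerisation.

Step 16
Reactants: 26 dibenzyl ether of the target macrocycle
Product: 27 target macrocycle CNP0179896.0
Conditions: H2 (1 atm), Pd/C, EtOAc/MeOH, rt
Reagents that add atoms: none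
Why: Hydrogenolysis of the two benzyl aryl ethers over palladium on carbon; the methyl ether, the diaryl ethers and the saturated bridges are unaffected, so the two phenols at A-4 and C-4 are released in the final step.

## Compound list

1 | isovanillin (3-hydroxy-4-methoxybenzaldehyde) | COc1ccc(C=O)cc1O | starting material
2 | 3-iodotoluene | Cc1cccc(I)c1 | starting material
3 | 4-methoxy-3-(3-methylphenoxy)benzaldehyde | COc1ccc(C=O)cc1Oc1cccc(C)c1 | intermediate
4 | 4-methoxy-3-(3-methylphenoxy)phenyl formate | COc1ccc(OC=O)cc1Oc1cccc(C)c1 | intermediate
5 | 4-methoxy-3-(3-methylphenoxy)phenol | COc1ccc(O)cc1Oc1cccc(C)c1 | intermediate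
6 | 4-methoxy-3-(3-methylphenoxy)phenyl N,N-diethylcarbamate | CCN(CC)C(=O)Oc1ccc(OC)c(Oc2cccc(C)c2)c1 | intermediate
7 | 2-lithio-4-methoxy-3-(3-methylphenoxy)phenyl N,N-diethylcarbamate | CCN(CC)C(=O)Oc1ccc(OC)c(Oc2cccc(C)c2)c1[Li] | intermediate
8 | 4-methoxy-3-(3-methylphenoxy)-2-(trimethylsilyl)phenyl N,N-diethylcarbamate | CCN(CC)C(=O)Oc1ccc(OC)c(Oc2cccc(C)c2)c1[Si](C)(C)C | intermediate
9 | 3-[3-(bromomethyl)phenoxy]-4-methoxy-2-(trimethylsilyl)phenyl N,N-diethylcarbamate | CCN(CC)C(=O)Oc1ccc(OC)c(Oc2cccc(CBr)c2)c1[Si](C)(C)C | intermediate
10 | {3-[3-(diethylcarbamoyloxy)-6-methoxy-2-(trimethylsilyl)phenoxy]benzyl}triphenylphosphonium bromide | CCN(CC)C(=O)Oc1ccc(OC)c(Oc2cccc(C[P+](c3ccccc3)(c3ccccc3)c3ccccc3)c2)c1[Si](C)(C)C.[Br-] | intermediate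
11 | 4-(benzyloxy)-3-hydroxybenzaldehyde | O=Cc1ccc(OCc2ccccc2)c(O)c1 | starting material
12 | 4-bromophenylboronic acid | OB(O)c1ccc(Br)cc1 | starting material
13 | 4-(benzyloxy)-3-(4-bromophenoxy)benzaldehyde | O=Cc1ccc(OCc2ccccc2)c(Oc2ccc(Br)cc2)c1 | intermediate
14 | {3-[3-(diethylcarbamoyloxy)-6-methoxy-2-(trimethylsilyl)phenoxy]benzylidene}triphenylphosphorane | CCN(CC)C(=O)Oc1ccc(OC)c(Oc2cccc(C=P(c3ccccc3)(c3ccccc3)c3ccccc3)c2)c1[Si](C)(C)C | intermediate
15 | 3-(3-{2-[4-(benzyloxy)-3-(4-bromophenoxy)phenyl]ethenyl}phenoxy)-4-methoxy-2-(trimethylsilyl)phenyl N,N-diethylcarbamate (E/Z mixture) | CCN(CC)C(=O)Oc1ccc(OC)c(Oc2cccc(C=Cc3ccc(OCc4ccccc4)c(Oc4ccc(Br)cc4)c3)c2)c1[Si](C)(C)C | intermediate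
16 | 3-(BCD-phenoxy)-4-methoxy-2-(trimethylsilyl)phenyl N,N-diethylcarbamate | CCN(CC)C(=O)Oc1ccc(OC)c(Oc2cccc(CCc3ccc(OCc4ccccc4)c(Oc4ccc(Br)cc4)c3)c2)c1[Si](C)(C)C | intermediate
17 | 3-(BCD-phenoxy)-4-methoxy-2-(trimethylsilyl)phenol | COc1ccc(O)c([Si](C)(C)C)c1Oc1cccc(c1)CCc1ccc(OCc2ccccc2)c(c1)Oc1ccc(Br)cc1 | intermediate
18 | 3-(BCD-phenoxy)-4-methoxy-2-(trimethylsilyl)phenyl trifluoromethanesulfonate | COc1ccc(OS(=O)(=O)C(F)(F)F)c([Si](C)(C)C)c1Oc1cccc(c1)CCc1ccc(OCc2ccccc2)c(c1)Oc1ccc(Br)cc1 | intermediate
19 | N,N-dimethylformamide | CN(C)C=O | starting material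
20 | 3-(BCD-phenoxy)-4-methoxybenzyne (aryne across A-4 and A-5) | COC1=C(Oc2cccc(c2)CCc2ccc(OCc3ccccc3)c(c2)Oc2ccc(Br)cc2)C#CC=C1 | intermediate
21 | 5-(BCD-phenoxy)-6-[(dimethylamino)methylidene]-4-methoxycyclohexa-2,4-dien-1-one (ortho-quinone methide) | CN(C)C=C1C(=O)C=CC(OC)=C1Oc1cccc(c1)CCc1ccc(OCc2ccccc2)c(c1)Oc1ccc(Br)cc1 | intermediate
22 | 2-(BCD-phenoxy)-6-hydroxy-3-methoxybenzaldehyde | COc1ccc(O)c(C=O)c1Oc1cccc(c1)CCc1ccc(OCc2ccccc2)c(c1)Oc1ccc(Br)cc1 | intermediate
23 | 6-(benzyloxy)-2-(BCD-phenoxy)-3-methoxybenzaldehyde | COc1ccc(OCc2ccccc2)c(C=O)c1Oc1cccc(c1)CCc1ccc(OCc2ccccc2)c(c1)Oc1ccc(Br)cc1 | intermediate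
24 | 1-(benzyloxy)-3-(BCD-phenoxy)-2-ethenyl-4-methoxybenzene | COc1ccc(OCc2ccccc2)c(C=C)c1Oc1cccc(c1)CCc1ccc(OCc2ccccc2)c(c1)Oc1ccc(Br)cc1 | intermediate
25 | 9-{2-[6-(benzyloxy)-2-(BCD-phenoxy)-3-methoxyphenyl]ethyl}-9-borabicyclo[3.3.1]nonane | COc1ccc(OCc2ccccc2)c(CCB2C3CCCC2CCC3)c1Oc1cccc(c1)CCc1ccc(OCc2ccccc2)c(c1)Oc1ccc(Br)cc1 | intermediate
26 | dibenzyl ether of the target macrocycle (benzyl on the A-4 and C-4 oxygens) | COc1ccc(OCc3ccccc3)c2c1Oc1cccc(c1)CCc1ccc(OCc3ccccc3)c(c1)Oc1ccc(cc1)CC2 | intermediate
27 | target macrocycle CNP0179896.0 (A-1 OMe, A-4 OH, C-4 OH) | COc1ccc(O)c2c1Oc1cccc(c1)CCc1ccc(O)c(c1)Oc1ccc(cc1)CC2 | target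

## Step count and least certain steps

Total step count: 16. Longest linear sequence: 15 steps (steps 1–6 and 8–16 from isovanillin); step 7 is a one-step side branch.

**Step 12 (key step).**
- What may go wrong: partial attack of the formamide oxygen at A-5 would erode regioselectivity. The phenoxide of 22 or the intermediate 21 may add to a second aryne if aryne generation is fast or water enters early. Ring B may capture the aryne intramolecularly at B-2, closing a dibenzofuran. Silicon may be lost by protonation before triflate departs.
- Fallback (from 17, returning at 23): the aryne is given up and the A-4 oxygen from the Dakin step is kept. Phenol 17 is benzylated (BnBr, K2CO3) to 1-(benzyloxy)-3-(BCD-phenoxy)-4-methoxy-2-(trimethylsilyl)benzene F1. ICl in CH2Cl2 at −78 °C replaces silicon by iodine through ipso-substitution, giving 1-(benzyloxy)-3-(BCD-phenoxy)-2-iodo-4-methoxybenzene F2. i-PrMgCl·LiCl in THF at −40 °C exchanges the iodide, well before the ring D bromide, to the arylmagnesium chloride F3, which is formylated with DMF to give 23.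

**Step 15.**
- What may go wrong: intermolecular coupling may lead to oligomers. The alkylborane may protodeboronate, or the alkylpalladium intermediate may undergo β-hydride elimination before reductive elimination, because transmetalation into a strained 18-membered palladacycle is slow.
- Fallback (from 24, returning at 27): the ring is closed by olefin metathesis instead. The ring D bromide of 24 is vinylated (potassium vinyltrifluoroborate, Pd(dppf)Cl2, Cs2CO3) to 1-(benzyloxy)-3-(3-{2-[4-(benzyloxy)-3-(4-ethenylphenoxy)phenyl]ethyl}phenoxy)-2-ethenyl-4-methoxybenzene F4. Ring-closing metathesis with second-generation Grubbs catalyst at high dilution gives the macrocyclic stilbene dibenzyl ether F5 (either alkene geometry). Hydrogenation over Pd/C saturates the alkene and removes both benzyl groups to give 27.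

**Step 5.**
- What may go wrong: electrophilic attack on ring A may compete with hydrogen abstraction, either as ring bromination or as ipso-attack of HBr or bromine at the A-5 C–Si bond with loss of silicon. A second bromination at the benzylic carbon is also possible.
- Fallback (from 8, returning at 18): the directing-group exchange is moved ahead of the bromination so that ring A is strongly deactivated. 8 is cleaved with Cp2Zr(H)Cl to 4-methoxy-3-(3-methylphenoxy)-2-(trimethylsilyl)phenol F6 and triflated (Tf2O, pyridine) to 4-methoxy-3-(3-methylphenoxy)-2-(trimethylsilyl)phenyl trifluoromethanesulfonate F7. Radical bromination gives 3-[3-(bromomethyl)phenoxy]-4-methoxy-2-(trimethylsilyl)phenyl trifluoromethanesulfonate F8, and PPh3 gives the corresponding benzyltriphenylphosphonium bromide F9. NaHMDS in THF at −78 °C forms the benzylidenephosphorane F10, which with 13 gives the stilbene triflate F11. Diimide reduction of F11 gives 18.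

**Step 9.**
- What may go wrong: diimide may disproportionate faster than it transfers hydrogen to the conjugated, electron-rich stilbene, leaving conversion incomplete.
- Fallback (from 15, returning at 16): homogeneous catalytic hydrogenation with H2 and RhCl(PPh3)3 in toluene/EtOH replaces the stoichiometric diimide transfer; it is selective for C=C over C–Br and O–benzyl. No new compound is involved.

## Further compounds

F1 | step 12 | 1-(benzyloxy)-3-(BCD-phenoxy)-4-methoxy-2-(trimethylsilyl)benzene | COc1ccc(OCc2ccccc2)c([Si](C)(C)C)c1Oc1cccc(c1)CCc1ccc(OCc2ccccc2)c(c1)Oc1ccc(Br)cc1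
F2 | step 12 | 1-(benzyloxy)-3-(BCD-phenoxy)-2-iodo-4-methoxybenzene | COc1ccc(OCc2ccccc2)c(I)c1Oc1cccc(c1)CCc1ccc(OCc2ccccc2)c(c1)Oc1ccc(Br)cc1
F3 | step 12 | [6-(benzyloxy)-2-(BCD-phenoxy)-3-methoxyphenyl]magnesium chloride | COc1ccc(OCc2ccccc2)c([Mg]Cl)c1Oc1cccc(c1)CCc1ccc(OCc2ccccc2)c(c1)Oc1ccc(Br)cc1
F4 | step 15 | 1-(benzyloxy)-3-(3-{2-[4-(benzyloxy)-3-(4-ethenylphenoxy)phenyl]ethyl}phenoxy)-2-ethenyl-4-methoxybenzene | COc1ccc(OCc2ccccc2)c(C=C)c1Oc1cccc(c1)CCc1ccc(OCc2ccccc2)c(c1)Oc1ccc(C=C)cc1
F5 | step 15 | macrocyclic stilbene dibenzyl ether (D–A bridge as CH=CH, geometry not fixed) | COc1ccc(OCc3ccccc3)c2c1Oc1cccc(c1)CCc1ccc(OCc3ccccc3)c(c1)Oc1ccc(cc1)C=C2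
F6 | step 5 | 4-methoxy-3-(3-methylphenoxy)-2-(trimethylsilyl)phenol | COc1ccc(O)c([Si](C)(C)C)c1Oc1cccc(C)c1
F7 | step 5 | 4-methoxy-3-(3-methylphenoxy)-2-(trimethylsilyl)phenyl trifluoromethanesulfonate | COc1ccc(OS(=O)(=O)C(F)(F)F)c([Si](C)(C)C)c1Oc1cccc(C)c1
F8 | step 5 | 3-[3-(bromomethyl)phenoxy]-4-methoxy-2-(trimethylsilyl)phenyl trifluoromethanesulfonate | COc1ccc(OS(=O)(=O)C(F)(F)F)c([Si](C)(C)C)c1Oc1cccc(CBr)c1
F9 | step 5 | (3-{6-methoxy-3-[(trifluoromethanesulfonyl)oxy]-2-(trimethylsilyl)phenoxy}benzyl)triphenylphosphonium bromide | COc1ccc(OS(=O)(=O)C(F)(F)F)c([Si](C)(C)C)c1Oc1cccc(C[P+](c2ccccc2)(c2ccccc2)c2ccccc2)c1.[Br-]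
F10 | step 5 | (3-{6-methoxy-3-[(trifluoromethanesulfonyl)oxy]-2-(trimethylsilyl)phenoxy}benzylidene)triphenylphosphorane | COc1ccc(OS(=O)(=O)C(F)(F)F)c([Si](C)(C)C)c1Oc1cccc(C=P(c2ccccc2)(c2ccccc2)c2ccccc2)c1
F11 | step 5 | 3-(3-{2-[4-(benzyloxy)-3-(4-bromophenoxy)phenyl]ethenyl}phenoxy)-4-methoxy-2-(trimethylsilyl)phenyl trifluoromethanesulfonate (E/Z mixture) | COc1ccc(OS(=O)(=O)C(F)(F)F)c([Si](C)(C)C)c1Oc1cccc(C=Cc2ccc(OCc3ccccc3)c(Oc3ccc(Br)cc3)c2)c1
F0 | step 9 | none | none
A1 | alternative 1 | diisopropyl ether of the target macrocycle | COc1ccc(OC(C)C)c2c1Oc1cccc(c1)CCc1ccc(OC(C)C)c(c1)Oc1ccc(cc1)CC2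
A2 | alternative 1 | 19-membered dibenzylic sulfone (D–A bridge as CH2–SO2–CH2) | COc1ccc(OC(C)C)c2c1Oc1cccc(c1)CCc1ccc(OC(C)C)c(c1)Oc1ccc(cc1)CS(=O)(=O)C2
A3 | alternative 2 | 3-(3-bromophenoxy)-4-methoxy-2-{2-[4-(triisopropylsilyloxy)phenyl]ethyl}phenol | COc1ccc(O)c(CCc2ccc(O[Si](C(C)C)(C(C)C)C(C)C)cc2)c1Oc1cccc(Br)c1
A4 | alternative 2 | 3-(3-bromophenoxy)-4-ethenyl-4-methoxy-2-{2-[4-(triisopropylsilyloxy)phenyl]ethyl}cyclobut-2-en-1-one (racemic) | C=CC1(OC)C(Oc2cccc(Br)c2)=C(CCc2ccc(O[Si](C(C)C)(C(C)C)C(C)C)cc2)C1=O
A5 | alternative 3 | macrocyclic 3-aryloxy quinone monoketal | O=C1C=CC(OC)(OC)C2=C1CCc1ccc(cc1)Oc1cc(ccc1OCc1ccccc1)CCc1cccc(c1)O2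
A6 | alternative 3 | open-chain 3-bromo quinone monoketal with ring B tert-butyldimethylsilyl ether | O=C1C=CC(OC)(OC)C(Br)=C1CCc1ccc(cc1)Oc1cc(ccc1OCc1ccccc1)CCc1cccc(O[Si](C)(C)C(C)(C)C)c1
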